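**Retrosynthetic overview**
- Target ⇐ its 1'-O-TBS ether ⇐ dearomative double C-prenylation of a tetrasubstituted acylphloroglucinol. No ring is built: the six-membered ring is the phloroglucinol nucleus bought as its tribenzyl ether, and it is dearomatised in the penultimate step.
- Acylphloroglucinol ⇐ per-benzyl ether (hydrogenolysis); isobutyryl group ⇐ aryllithium + isobutyraldehyde, then oxidation.
- Aryl–C1' bond and the C1' stereocentre ⇐ chelation-controlled addition of the mono-Grignard reagent of 2,4-dibromo-1,3,5-tris(benzyloxy)benzene to (S)-2-(benzyloxy)-3-methylbutanal.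
- C2' stereocentre ⇐ ketoreductase reduction of achiral ethyl 3-methyl-2-oxobutanoate.

Assumption: the target's enolised β-triketone is treated as the tautomer drawn in the given SMILES, and 1,3,5-tris(benzyloxy)benzene is taken as a purchasable phloroglucinol ether.

**Step 1**
Reactants: 1 ethyl 3-methyl-2-oxobutanoate
Product: 2 ethyl (2S)-2-hydroxy-3-methylbutanoate
Conditions: (S)-selective ketoreductase (KRED, NADPH-dependent oxidoreductase), NADP+ (cat.), i-PrOH (10 vol%), KH2PO4/K2HPO4 buffer pH 7.0, MgSO4 (2 mM), 30 °C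
Reagents that add atoms: none
Why: Ketoreductase-catalysed asymmetric ketone reduction with isopropanol-coupled cofactor recycling; the enzyme delivers hydride from NADPH to the Re face of the α-keto ester, setting the (S) carbinol (C2' of the target), typically in >99% ee.

**Step 2**
Reactants: 2 ethyl (2S)-2-hydroxy-3-methylbutanoate
Product: 3 ethyl (2S)-2-(benzyloxy)-3-methylbutanoate
Conditions: BnOC(=NH)CCl3, TfOH (cat.), cyclohexane/CH2Cl2 2:1, 0 °C to rt
Reagents that add atoms: benzyl 2,2,2-trichloroacetimidate, ClC(Cl)(Cl)C(=N)OCc1ccccc1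
Why: Acid-catalysed O-benzylation with a trichloroacetimidate avoids the basic conditions that would racemise an α-hydroxy ester, and the benzyl ether is the chelating group needed in step 5.

**Step 3**
Reactants: 3 ethyl (2S)-2-(benzyloxy)-3-methylbutanoate
Product: 4 (2S)-2-(benzyloxy)-3-methylbutanal
Conditions: i-Bu2AlH (1.1 equiv), CH2Cl2, −78 °C; MeOH, then aq. potassium sodium tartrate; used crude at once
Reagents that add atoms: none
Why: Partial DIBAL reduction of an α-alkoxy ester stops at the chelate-stabilised tetrahedral aluminate at −78 °C, and the configurationally labile aldehyde is not stored or chromatographed.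

**Step 4**
Reactants: 5 1,3,5-tris(benzyloxy)benzene
Product: 6 2,4-dibromo-1,3,5-tris(benzyloxy)benzene
Conditions: NBS (2.05 equiv), CH2Cl2, 0 °C, dark
Reagents that add atoms: N-bromosuccinimide, BrN1C(=O)CCC1=O
Why: Electrophilic aromatic bromination of the very electron-rich triether is fast and stoichiometry-controlled, and the three ring positions are equivalent so only one dibromide can form.

**Step 5**
Reactants: 6 2,4-dibromo-1,3,5-tris(benzyloxy)benzene; 4 (2S)-2-(benzyloxy)-3-methylbutanal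
Product: 9 (1S,2S)-2-(benzyloxy)-1-[3-bromo-2,4,6-tris(benzyloxy)phenyl]-3-methylbutan-1-ol, via monolithio arene 7 (not isolated), via aryl Grignard reagent 8 (not isolated)
Conditions: n-BuLi (1.0 equiv), Et2O/THF 9:1, −78 °C; MgBr2·OEt2 (1.3 equiv), −78 to −20 °C; then 4 in CH2Cl2, −78 °C
Reagents that add atoms: none
Why: Single bromine–lithium exchange and transmetalation to magnesium are followed by a Cram-chelate Grignard addition, in which Mg bridges the aldehyde and benzyloxy oxygens and the aryl group attacks anti to the isopropyl group, giving the 1,2-syn (1S,2S) alcohol (the minor anti epimer is removed by chromatography).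

**Step 6**
Reactants: 9 (1S,2S)-2-(benzyloxy)-1-[3-bromo-2,4,6-tris(benzyloxy)phenyl]-3-methylbutan-1-ol
Product: 10 [(1S,2S)-2-(benzyloxy)-1-[3-bromo-2,4,6-tris(benzyloxy)phenyl]-3-methylbutoxy](tert-butyl)dimethylsilane
Conditions: TBSOTf, 2,6-lutidine, CH2Cl2, −78 to 0 °C
Reagents that add atoms: tert-butyldimethylsilyl trifluoromethanesulfonate, CC(C)(C)[Si](C)(C)OS(=O)(=O)C(F)(F)F
Why: Silyl triflate silylation under basic buffering protects the hindered, ionisation-prone benzylic alcohol without acid, so C1' keeps its configuration.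

**Step 7**
Reactants: 10 the TBS ether from step 6; 11 2-methylpropanal (isobutyraldehyde)
Product: 13 1-{2,4,6-tris(benzyloxy)-3-[(1S,2S)-2-(benzyloxy)-1-(tert-butyldimethylsilyloxy)-3-methylbutyl]phenyl}-2-methylpropan-1-ol (about 1:1 epimers at the new carbinol), via aryllithium 12 (not isolated)
Conditions: n-BuLi (1.1 equiv), THF, −78 °C; then 11, −78 °C
Reagents that add atoms: none
Why: Bromine–lithium exchange followed by 1,2-addition of the aryllithium to the aldehyde is fast at −78 °C, where ortho-benzyloxy aryllithiums are stable; the new carbinol centre is destroyed in the next step.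

**Step 8**
Reactants: 13 the epimeric benzylic alcohols from step 7
Product: 14 1-{2,4,6-tris(benzyloxy)-3-[(1S,2S)-2-(benzyloxy)-1-(tert-butyldimethylsilyloxy)-3-methylbutyl]phenyl}-2-methylpropan-1-one
Conditions: Dess–Martin periodinane, pyridine, CH2Cl2, 0 °C to rt
Reagents that add atoms: none
Why: Dess–Martin oxidation converts the hindered secondary benzylic alcohol to the aryl ketone under buffered, near-neutral conditions that leave the silyl and benzyl ethers and both side-chain stereocentres alone.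

**Step 9**
Reactants: 14 the tetrabenzyl aryl ketone from step 8
Product: 15 1-{3-[(1S,2S)-1-(tert-butyldimethylsilyloxy)-2-hydroxy-3-methylbutyl]-2,4,6-trihydroxyphenyl}-2-methylpropan-1-one
Conditions: H2 (1 atm), 10% Pd/C, EtOAc, rt
Reagents that add atoms: none
Why: Catalytic hydrogenolysis cleaves the three aryl benzyl ethers and the alkyl benzyl ether, while the hindered benzylic C–OSi bond and the hydrogen-bonded aryl ketone are reduced much more slowly in a neutral, alcohol-free solvent.

**Step 10**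
Reactants: 15 the acylphloroglucinol from step 9; 16 1-bromo-3-methylbut-2-ene (prenyl bromide)
Product: 18 4-[(1S,2S)-1-(tert-butyldimethylsilyloxy)-2-hydroxy-3-methylbutyl]-3,5-dihydroxy-6,6-bis(3-methylbut-2-en-1-yl)-2-(2-methylpropanoyl)cyclohexa-2,4-dien-1-one, via mono-C-prenyl arene 17 (not isolated)
Conditions: NaOMe (3.2 equiv), MeOH, 0 °C; 16 (2.2 equiv), 0 °C to rt; cold aq. citric acid work-up
Reagents that add atoms: none
Why: Phenoxide C-alkylation in a protic medium puts the first prenyl group on the only free ring carbon and the second on the same carbon (less hindered than the carbon carrying the branched silyloxyalkyl chain), a dearomative alkylation of the kind used for lupulones, which gives the gem-diprenyl dienone without touching the stereocentres.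

**Step 11**
Reactants: 18 the silyl-protected dienone from step 10
Product: 19 3,5-dihydroxy-4-[(1S,2S)-1,2-dihydroxy-3-methylbutyl]-6,6-bis(3-methylbut-2-en-1-yl)-2-(2-methylpropanoyl)cyclohexa-2,4-dien-1-one (target)
Conditions: HF·pyridine, pyridine, THF, 0 °C to rt
Reagents that add atoms: none
Why: Buffered fluoride desilylation frees the 1'-hydroxyl without the strong acid or base that would dehydrate or retro-aldolise the carbinol next to the enolised triketone, and any silyl group that migrated to O-2' in step 10 is removed in the same operation.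

**Compound list**
1 | ethyl 3-methyl-2-oxobutanoate | CCOC(=O)C(=O)C(C)C | starting material
2 | ethyl (2S)-2-hydroxy-3-methylbutanoate | CCOC(=O)[C@@H](O)C(C)C | intermediate
3 | ethyl (2S)-2-(benzyloxy)-3-methylbutanoate | CCOC(=O)[C@@H](OCc1ccccc1)C(C)C | intermediate
4 | (2S)-2-(benzyloxy)-3-methylbutanal | O=C[C@@H](OCc1ccccc1)C(C)C | intermediate
5 | 1,3,5-tris(benzyloxy)benzene | c1ccc(COc2cc(OCc3ccccc3)cc(OCc3ccccc3)c2)cc1 | starting material
6 | 2,4-dibromo-1,3,5-tris(benzyloxy)benzene | Brc1c(OCc2ccccc2)cc(OCc2ccccc2)c(Br)c1OCc1ccccc1 | intermediate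
7 | 3-bromo-2,4,6-tris(benzyloxy)phenyllithium | [Li]c1c(OCc2ccccc2)cc(OCc2ccccc2)c(Br)c1OCc1ccccc1 | intermediate
8 | 3-bromo-2,4,6-tris(benzyloxy)phenylmagnesium bromide | Br[Mg]c1c(OCc2ccccc2)cc(OCc2ccccc2)c(Br)c1OCc1ccccc1 | intermediate
9 | (1S,2S)-2-(benzyloxy)-1-[3-bromo-2,4,6-tris(benzyloxy)phenyl]-3-methylbutan-1-ol | Brc1c(OCc2ccccc2)cc(OCc2ccccc2)c([C@H](O)[C@@H](OCc2ccccc2)C(C)C)c1OCc1ccccc1 | intermediate
10 | [(1S,2S)-2-(benzyloxy)-1-[3-bromo-2,4,6-tris(benzyloxy)phenyl]-3-methylbutoxy](tert-butyl)dimethylsilane | Brc1c(OCc2ccccc2)cc(OCc2ccccc2)c([C@H](O[Si](C)(C)C(C)(C)C)[C@@H](OCc2ccccc2)C(C)C)c1OCc1ccccc1 | intermediate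
11 | 2-methylpropanal (isobutyraldehyde) | CC(C)C=O | starting material
12 | 2,4,6-tris(benzyloxy)-3-[(1S,2S)-2-(benzyloxy)-1-(tert-butyldimethylsilyloxy)-3-methylbutyl]phenyllithium | [Li]c1c(OCc2ccccc2)cc(OCc2ccccc2)c([C@H](O[Si](C)(C)C(C)(C)C)[C@@H](OCc2ccccc2)C(C)C)c1OCc1ccccc1 | intermediate
13 | 1-{2,4,6-tris(benzyloxy)-3-[(1S,2S)-2-(benzyloxy)-1-(tert-butyldimethylsilyloxy)-3-methylbutyl]phenyl}-2-methylpropan-1-ol (both epimers at the carbinol carbon) | CC(C)C(O)c1c(OCc2ccccc2)cc(OCc2ccccc2)c([C@H](O[Si](C)(C)C(C)(C)C)[C@@H](OCc2ccccc2)C(C)C)c1OCc1ccccc1 | intermediate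
14 | 1-{2,4,6-tris(benzyloxy)-3-[(1S,2S)-2-(benzyloxy)-1-(tert-butyldimethylsilyloxy)-3-methylbutyl]phenyl}-2-methylpropan-1-one | CC(C)C(=O)c1c(OCc2ccccc2)cc(OCc2ccccc2)c([C@H](O[Si](C)(C)C(C)(C)C)[C@@H](OCc2ccccc2)C(C)C)c1OCc1ccccc1 | intermediate
15 | 1-{3-[(1S,2S)-1-(tert-butyldimethylsilyloxy)-2-hydroxy-3-methylbutyl]-2,4,6-trihydroxyphenyl}-2-methylpropan-1-one | CC(C)C(=O)c1c(O)cc(O)c([C@H](O[Si](C)(C)C(C)(C)C)[C@@H](O)C(C)C)c1O | intermediate
16 | 1-bromo-3-methylbut-2-ene (prenyl bromide) | CC(C)=CCBr | starting material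
17 | 1-{3-[(1S,2S)-1-(tert-butyldimethylsilyloxy)-2-hydroxy-3-methylbutyl]-2,4,6-trihydroxy-5-(3-methylbut-2-en-1-yl)phenyl}-2-methylpropan-1-one | CC(C)C(=O)c1c(O)c(CC=C(C)C)c(O)c([C@H](O[Si](C)(C)C(C)(C)C)[C@@H](O)C(C)C)c1O | intermediate
18 | 4-[(1S,2S)-1-(tert-butyldimethylsilyloxy)-2-hydroxy-3-methylbutyl]-3,5-dihydroxy-6,6-bis(3-methylbut-2-en-1-yl)-2-(2-methylpropanoyl)cyclohexa-2,4-dien-1-one | CC(C)=CCC1(CC=C(C)C)C(=O)C(C(=O)C(C)C)=C(O)C([C@H](O[Si](C)(C)C(C)(C)C)[C@@H](O)C(C)C)=C1O | intermediate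
19 | 3,5-dihydroxy-4-[(1S,2S)-1,2-dihydroxy-3-methylbutyl]-6,6-bis(3-methylbut-2-en-1-yl)-2-(2-methylpropanoyl)cyclohexa-2,4-dien-1-one | CC(C)=CCC1(CC=C(C)C)C(=O)C(C(=O)C(C)C)=C(O)C([C@H](O)[C@@H](O)C(C)C)=C1O | target

**Totals**
Total step count: 11. Longest linear sequence: 10 steps (1 → 2 → 3 → 4 → 9 → 10 → 13 → 14 → 15 → 18 → 19).

**Steps most likely to fail**

Step 5 (hindered, diastereoselective aryl addition). The chelate control may be eroded by the ether solvent or by the bulk of the di-ortho-substituted aryl nucleophile. The fallback sets out from 3 and 6 and comes back at 9. Ester 3 is converted with MeNH(OMe)·HCl and i-PrMgCl (THF, −20 °C) into the Weinreb amide (2S)-2-(benzyloxy)-N-methoxy-N,3-dimethylbutanamide F1. The monolithio arene 7, made from 6 as before, is acylated with it (THF, −78 to −40 °C) to the aryl ketone (2S)-2-(benzyloxy)-1-[3-bromo-2,4,6-tris(benzyloxy)phenyl]-3-methylbutan-1-one F2. Reduction with LiBH(s-Bu)3 (THF, −78 °C) under Felkin–Anh, non-chelation control delivers hydride anti to the benzyloxy group and gives the same 1,2-syn alcohol 9, so C1' is set by carbonyl reduction instead of C–C bond formation.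

Step 10 (dearomative gem-diprenylation). O-prenylation, over-alkylation or attack at the side-chain-bearing carbon could lower the yield. The fallback sets out from 15 and comes back at 18. Tsuji–Trost allylation with Pd(PPh3)4 (zerovalent palladium, 5 mol%) and allyl methyl carbonate (2.2 equiv) in THF at rt is C-selective, because O-allyl products re-ionise. It passes through the mono-allyl arene 1-{3-[(1S,2S)-1-(tert-butyldimethylsilyloxy)-2-hydroxy-3-methylbutyl]-2,4,6-trihydroxy-5-(prop-2-en-1-yl)phenyl}-2-methylpropan-1-one F3 to the gem-diallyl dienone 4-[(1S,2S)-1-(tert-butyldimethylsilyloxy)-2-hydroxy-3-methylbutyl]-3,5-dihydroxy-2-(2-methylpropanoyl)-6,6-di(prop-2-en-1-yl)cyclohexa-2,4-dien-1-one F4. Double olefin cross-metathesis with excess 2-methyl-2-butene (second-generation Grubbs catalyst RuCl2(=CHPh)(H2IMes)(PCy3), CH2Cl2, 40 °C) then turns both allyl groups into prenyl groups and gives 18.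

Step 11 (final desilylation of a hindered silyl ether next to a dehydration-prone carbinol). The fallback sets out from 15 and comes back at 19. The silyl group is removed at the more robust aromatic stage with Bu4NF/AcOH in THF, giving the free diol 1-{3-[(1S,2S)-1,2-dihydroxy-3-methylbutyl]-2,4,6-trihydroxyphenyl}-2-methylpropan-1-one F5. The prenylation conditions of step 10 applied to F5 pass through the mono-prenyl arene 1-{3-[(1S,2S)-1,2-dihydroxy-3-methylbutyl]-2,4,6-trihydroxy-5-(3-methylbut-2-en-1-yl)phenyl}-2-methylpropan-1-one F6 and give 19 directly, so no deprotection is needed after dearomatisation.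

**Further compounds**
F1 | step 5 | (2S)-2-(benzyloxy)-N-methoxy-N,3-dimethylbutanamide | CON(C)C(=O)[C@@H](OCc1ccccc1)C(C)C
F2 | step 5 | (2S)-2-(benzyloxy)-1-[3-bromo-2,4,6-tris(benzyloxy)phenyl]-3-methylbutan-1-one | Brc1c(OCc2ccccc2)cc(OCc2ccccc2)c(C(=O)[C@@H](OCc2ccccc2)C(C)C)c1OCc1ccccc1
F3 | step 10 | 1-{3-[(1S,2S)-1-(tert-butyldimethylsilyloxy)-2-hydroxy-3-methylbutyl]-2,4,6-trihydroxy-5-(prop-2-en-1-yl)phenyl}-2-methylpropan-1-one | CC(C)C(=O)c1c(O)c(CC=C)c(O)c([C@H](O[Si](C)(C)C(C)(C)C)[C@@H](O)C(C)C)c1O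
F4 | step 10 | 4-[(1S,2S)-1-(tert-butyldimethylsilyloxy)-2-hydroxy-3-methylbutyl]-3,5-dihydroxy-2-(2-methylpropanoyl)-6,6-di(prop-2-en-1-yl)cyclohexa-2,4-dien-1-one | C=CCC1(CC=C)C(=O)C(C(=O)C(C)C)=C(O)C([C@H](O[Si](C)(C)C(C)(C)C)[C@@H](O)C(C)C)=C1O
F5 | step 11 | 1-{3-[(1S,2S)-1,2-dihydroxy-3-methylbutyl]-2,4,6-trihydroxyphenyl}-2-methylpropan-1-one | CC(C)C(=O)c1c(O)cc(O)c([C@H](O)[C@@H](O)C(C)C)c1O
F6 | step 11 | 1-{3-[(1S,2S)-1,2-dihydroxy-3-methylbutyl]-2,4,6-trihydroxy-5-(3-methylbut-2-en-1-yl)phenyl}-2-methylpropan-1-one | CC(C)C(=O)c1c(O)c(CC=C(C)C)c(O)c([C@H](O)[C@@H](O)C(C)C)c1O
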